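Remarks on the chemistry (one line each)
- Locants: decalin carbons are C1–C10 (C4 bears the carboxyl carbon and a methyl, C8 a methyl and an oxygen, C10 a methyl); the chain on C9 is C11–C12–C13 and C13 carries the exocyclic CH2; the peroxide part is C14 (dioxane CH bonded to C13), C15 (CH2), C16 (CH–O), C17 (C–OO, methyl), C18 (CH2), C19 (lactone carbonyl); α is the face opposite the C10 methyl.
- Configuration: the target's descriptors (14R,16S,17R) place the lactone oxygen on C16 and the C18 methylene on C17 on opposite faces of the dioxane, so the lactone–dioxane junction is planned as trans; amide 10 and lactone 14 carry the target's configuration at C4, C5, C8, C9, C10 (and C6 in 14), so no structure needed correction.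
- Supply: neoabietic acid, a pine resin acid and double-bond isomer of abietic acid, is assumed to be purchasable; it has the same C4, C5 and C10 as dehydroabietic acid, which would first need its isopropyl group exchanged for oxygen and a dissolving-metal reduction before ring C could be cleaved.

## Structural features

The target is a C25 methyl ester in which a trans-fused decalin (rings A and B) carries at C9 a two-carbon tether ending in a 1,1-disubstituted alkene (C13=CH2), and C13 is bonded to C14 of a 1,2-dioxane that shares its C16–C17 bond with a γ-lactone. The decalin holds six stereocentres in two contiguous runs, C4 (quaternary, ester α, methyl β)–C5–C6 (α-hydroxyl) and C8 (tertiary α-hydroxyl, β-methyl)–C9–C10 (quaternary). The peroxide bicycle holds three more, C16 and C17 adjacent and C14 one methylene away. Because the lactone is trans-fused, C16–O and C17–C18 are both equatorial on the dioxane, the C17 methyl is axial and the C13 substituent on C14 is axial too, so C14 cannot be set by any equilibrating ring closure. Fragile groups are the O–O bond (reducing metals, phosphines, hydrides; base, since C14–H is allylic and α to the peroxide), the 6α-hydroxyl/C4 ester pair (relactonisation), the tertiary C8 alcohol, the exocyclic alkene and the strained lactone. Rings A and B with the C4 carboxyl/methyl pattern are those of the abietane resin acids, so C4, C5, C9 and C10 can be bought; the real difficulties are an α-oxygen on the unactivated C6 methylene next to a quaternary carbon, and a late, stereodefined peroxide. The key step exploits the fact that in the trans-decalin the equatorial 4α-carboxyl carbon and the equatorial C6–H are syn-1,3 (peri) across C5: a nitrogen radical on the C4 carboxamide reaches C6–H through a six-membered transition state, and the five-membered lactone that follows can only bridge the α face of ring B.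

## Logic of the disconnections

39 is first cut at the acyl–oxygen bond C19–O(C16) of the γ-lactone, with C19 lowered to the alcohol level; this gives 36, and silylation of its C6, C8 and C19 hydroxyls gives 35. The reason is that a C19 carbonyl must not coexist with a free hydroperoxide on C17 (it would close to a five-membered peroxylactone), whereas a silyl ether is inert. The gain is a lactone replaced by a 1,4-diol and one kind of protecting group. The demand is an oxidant that takes the primary C19 alcohol and the derived lactol but not the C6 alcohol, and two steps that neither reduce nor base-cleave the O–O bond.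

35 is cut at O–C14, which leads to 34, and 34 is cut at C17–O(O), which leads to 33. An axial C13 substituent on C14 can only come from a stereospecific displacement with inversion, and the trans relation of C16–O and C17–C18 is exactly what anti opening of an E-configured epoxide at C17 delivers. The gain is that three peroxide-ring stereocentres reduce to one carbinol and one epoxide. The demands are attack of hydrogen peroxide at C17 only and with inversion, survival of the allylic sulfonate under acid, and substitution at C14 faster than elimination or allylic transposition.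

33 goes back through 32 and 31 to 30, which is cut at C13–C14 into 20 and 28. This bond joins an sp2 carbon to a carbinol, the retron of an alkenylchromium addition to an aldehyde, and it divides the molecule into the decalin and a six-carbon piece. Since the remote C16 centre cannot control C14, the carbinol is erased (31) and reset by a catalyst-controlled reduction (32). The demand is that the epoxide of 28 survives chromium salts and the ketone stage.

28 comes from 27 by oxidation, and 27 from 26 by cutting both C–O bonds of the epoxide; 26 is cut at C15–C16 and at the C17–methyl bond into 22 and 23, and 22 is the silyl ether of 21. Syn carbometallation of the alkyne fixes the E geometry, and one enantioselective epoxidation then sets C16 and C17 together. The demand is high facial selectivity on an unfunctionalised trisubstituted alkene.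

20 is traced through 19 and 17 to 16 by functional-group changes at C13 and protection at C6, and 16 is derived from 14 by cutting the acyl–oxygen bond of the bridging lactone. The lactone is the form in which the C6 oxygen is introduced and it delivers the C4 methyl ester and the 6α-alcohol in one operation. The demands are an opening that cannot revert (the hydroxy ester would relactonise) and chemistry at the C13 ester that leaves the hindered C4 ester alone.

14 is cut at C6–O to give 10; this is the strategic cut, because it replaces an oxygenated stereocentre by a methylene and lets the C4 carboxyl group place its own oxygen on C6. The demands on 10 are a primary amide on the 4α-carbon, no free hydroxyl (a hypoiodite would form at C8, hence the silyl ether), no free carboxylic acid (an acyl hypoiodite would decarboxylate, hence the C13 ester) and no benzylic or allylic C–H (hence ring C is already excised).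

10 is simplified through 8 (amide to acid), 6 (silyl ether to alcohol), 5 (C8–O bond, hydration of the exocyclic alkene from the α face), 4 (alkene to ketone) and 3 (ester to acid) to 1, by reconnecting C8 and C13 through one ring carbon and restoring the isopropylidene group. Cleaving both double bonds of ring C of 1 releases C8 as a ketone and C13 as an acid and leaves C4, C5, C9 and C10 untouched. The demands are complete cleavage at the enone stage, esterification of the C13 acid only, and delivery of oxygen to C8 from the face opposite the C10 methyl.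

## Other disconnections considered

Alternative 1: The cut is through C4–C5, C9–C10 and O–C8, so that rings A and B unravel to the open-chain epoxy dienoic acid A1. In the forward step SnCl4 would ionise the epoxide of A1 at C4, the C5=C10 and C8=C9 alkenes would close rings A and B through chair-like transition states, and the carboxyl group would capture the C8 cation to give the tricyclic lactone A2.
- In its favour: two carbocycles, the lactone and the relative configuration of C5, C8, C9 and C10 come from one step. The 8α-oxygen arrives with the cyclisation, which is better than the chosen plan, where C8 costs a methylenation and a hydration (steps 3 and 4). The C6 oxygen is present from the start, so no C–H functionalisation is needed, and the route does not depend on a resin acid.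
- Against it here: the C6 benzyloxy group is allylic to the C5=C10 alkene, which deactivates the first ring closure and offers SnCl4 a second site of ionisation. C6 must be set in the open chain and matched to the epoxide. A2 carries a C3 hydroxyl that the target lacks, has C4 at the alcohol level, and ends the C9 chain at C12 as a lactone carbonyl, so C13 must still be added.
- Comparison: on structure the two plans are equal in fixing the C4 quaternary centre stereospecifically (epoxide geometry there, chiral pool here). On mechanism a cationic cascade rests on the folding of a flexible chain, whereas the chosen radical step has site and face fixed by a rigid ring, so the chosen plan is the more secure. On step economy the chosen plan reaches 14 in seven steps, while the alternative would need a multistep assembly of A1 followed by deoxygenation at C3, oxidation at C4 and homologation at C12.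

Alternative 2: The cut is through C5–C10 and C3–C4, giving the triene ester A3, in which a tiglate-type dienophile (C4=C5) is tethered through C6–C9 to a diene (C10=C1–C2=C3). In the forward step heating or Me2AlCl would bring about the intramolecular Diels–Alder reaction of A3 to the octalin A4.
- In its favour: both rings and both quaternary centres (C4, C10) form in one suprafacial step. The C4 ester is already at the right oxidation level, which equals the chosen plan. The C6 and C8 oxygens are in place before ring formation, which is better than the chosen plan in that neither C–H oxidation nor hydration is required.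
- Against it here: the diene terminus C10 is fully substituted with its methyl on the inside, which disfavours the s-cis conformer and slows the cycloaddition. The trans ring fusion with a 4α-ester needs the ester-endo transition state, and the α-methyl of the dienophile and the three stereocentres in the tether may erode that preference. A4 has a C1=C2 alkene to remove, and its acetonide ties O8 to C11, so the whole side chain from C12 onwards must still be built. C6, C8 (a tertiary ether) and C9 must first be made by asymmetric synthesis in an acyclic setting.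
- Comparison: the pericyclic mechanism is predictable in relative configuration but not in facial or endo/exo control, whereas the chosen plan inherits four centres and creates C6 under geometric constraint. In step count the alternative is longer before and after its key step.

Alternative 3: The cut is at O–C14 of the dioxane, leading to the hydroxy hydroperoxy mesylate A5. In the forward step Cs2CO3 would make the C17 hydroperoxide of A5 displace the allylic mesylate at C14 with inversion to give the dioxane A6.
- In its favour: the closure is stereospecific and is the one reliable way to the axial C14 substituent; it is mild and comes after the fragment union.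
- Against it here: as the step that carries a whole plan it addresses only the side chain and leaves the C6 oxygenation unsolved. A5 protects C19 as a 4-methoxybenzyl ether, which needs its own oxidative removal before the lactone can be formed, and it has already given up the C8 silyl ether.
- Comparison: on this bond the alternative is the equal of the chosen plan, because step 21 (34 to 35) closes the same O–C14 bond by the same mechanism. The alternative is the better in that a 4-methoxybenzyl ether should be indifferent to the acid of the perhydrolysis, where a primary silyl ether may be lost. The chosen plan is one step shorter after the ring closure because all protecting groups leave together.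

Key step: step 7

Step 1
Reactants: 1 neoabietic acid
Product: 3 keto diacid (C8 ketone; C13 and C4 carboxylic acids), via enone acid 2 (not isolated)
Conditions: O3 (excess), CH2Cl2/MeOH, −78 °C; then 30% H2O2, aq. NaOH, 0 °C → rt; then H3O+
Reagents that add atoms: ozone, [O-][O+]=O; hydrogen peroxide, OO
Why: Ozonolysis should cleave the electron-rich exocyclic tetrasubstituted alkene first (acetone leaves, giving 2) and then the enone alkene; oxidative work-up degrades the α-keto aldehyde so formed to the C13 acid with loss of one carbon as formic acid (ozonolysis of a conjugated enone to a nor keto acid). C9 becomes α to a ketone but already has the thermodynamically preferred equatorial side chain, so no stereocentre is at risk.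

Step 2
Reactants: 3 keto diacid
Product: 4 keto ester acid (C13 methyl ester; free C4 acid)
Conditions: MeOH, H2SO4 (cat.), rt
Reagents that add atoms: methanol, CO
Why: Fischer esterification discriminates on steric grounds: the chain acid at C13 esterifies at room temperature, the C4 acid on a quaternary ring carbon does not. It is done now, before an acid-sensitive alkene or tertiary alcohol exists.

Step 3
Reactants: 4 keto ester acid
Product: 5 methylene ester acid (C8=CH2)
Conditions: Ph3PCH3Br, KN(SiMe3)2, THF, 0 → 45 °C (3 equiv of ylide)
Reagents that add atoms: methyltriphenylphosphonium bromide, C[P+](c1ccccc1)(c1ccccc1)c1ccccc1.[Br-]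
Why: Wittig methylenation of a moderately hindered cyclohexanone; the C4 acid travels as its potassium salt and costs one equivalent of ylide. Base-free excess is avoided so that the ketone enolate does not condense with the C13 ester, and any equilibration at C9 can only reinforce the equatorial side chain.

Step 4
Reactants: 5 methylene ester acid
Product: 6 hydroxy ester acid (8α-OH; 8β-CH3)
Conditions: Mn(dpm)3 (cat., dpm = 2,2,6,6-tetramethylheptane-3,5-dionate), PhSiH3, O2 (1 atm), i-PrOH/CH2Cl2, 0 °C → rt
Reagents that add atoms: dioxygen, O=O
Why: Mukaiyama hydration: hydrogen-atom transfer from a manganese hydride to the CH2 terminus gives the tertiary C8 radical, which is captured by O2 and reduced by the silane to the alcohol. Capture should occur on the α (equatorial) face because the β face is shielded by the syn-axial C10 methyl, which gives the 8α-alcohol and an axial C8 methyl.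

Step 5
Reactants: 6 hydroxy ester acid
Product: 8 silyl ether acid (8α-OTES; free C4 acid), via bis-silyl compound 7 (not isolated)
Conditions: TESOTf, 2,6-lutidine, CH2Cl2, −40 → 0 °C; then aq. NaHCO3, THF, rt
Reagents that add atoms: triethylsilyl trifluoromethanesulfonate, CC[Si](CC)(CC)OS(=O)(=O)C(F)(F)F
Why: A silyl triflate is needed to silylate the tertiary alcohol; the acid is silylated too and the labile silyl ester of 7 is hydrolysed in the work-up. The ether blocks hypoiodite formation at C8 in step 7 and cyclisation of the C8 oxygen onto the C13 ester.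

Step 6
Reactants: 8 silyl ether acid
Product: 10 carboxamide (C4α-CONH2; 8α-OTES; C13 methyl ester), via acid chloride 9 (not isolated)
Conditions: 1-chloro-N,N,2-trimethylprop-1-en-1-amine, CH2Cl2, 0 °C → rt; then NH3 (in dioxane), 0 °C
Reagents that add atoms: ammonia, N
Why: The hindered C4 acid needs acid-chloride activation, and the α-chloroenamine provides it under neutral conditions that spare the silyl ether; ammonolysis of the acid chloride is far faster than attack of ammonia on the C13 methyl ester at 0 °C.

Step 7
Reactants: 10 carboxamide
Product: 14 γ-lactone (C4 carbonyl–O–C6α bridge; 8α-OTES; C13 methyl ester), via N-iodoamide 11 (not isolated), via 6-iodo amide 12 (not isolated), via iminolactone 13 (not isolated)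
Conditions: PhI(OAc)2, I2, CH2Cl2, hν (visible), rt; then THF/H2O, rt
Reagents that add atoms: water, O
Why: Acetyl hypoiodite formed from PhI(OAc)2 and I2 N-iodinates the primary amide to 11, light homolyses the N–I bond, and the amidyl radical takes a hydrogen from C6 through a six-membered chair-like transition state (1,5-hydrogen transfer). The C6 radical picks up iodine to give 12, whose iodide is activated by the trivalent-iodine oxidant and leaves as the amide oxygen attacks C6; the iminolactone 13 is then hydrolysed by water to 14. The closest known reaction type is the Hofmann–Löffler–Freytag-type photolysis of N-iodoamides, which gives γ-lactones after hydrolysis of the iminolactone. The one ring that forms is five-membered and closes in the 5-exo-tet mode through oxygen. The one new stereocentre, C6, is controlled by the tether: the carbonyl sits equatorial (α) on C4 of a rigid trans-decalin and can reach C6 only from the α face, whichever epimer of 12 is formed, because closure passes through a cation-like C6. The step needs site selectivity (C6 over C2, the methyls and the side chain), closure through oxygen and not nitrogen, and hydrogen transfer faster than Hofmann-type rearrangement. The substrate secures these by the peri (syn-1,3) arrangement of the 4α-carbonyl and C6–H across C5, by having no benzylic or allylic C–H once ring C is gone, by carrying no free hydroxyl or carboxyl group, and by a non-nucleophilic medium in which the neutral amide oxygen is the best internal nucleophile.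

Step 8
Reactants: 14 γ-lactone
Product: 16 hydroxy diester (6α-OH; C4 and C13 methyl esters; 8α-OTES), via dilithium dicarboxylate 15 (not isolated)
Conditions: LiOH, THF/MeOH/H2O, 50 °C; evaporate; then MeI, DMF, rt
Reagents that add atoms: lithium hydroxide, [Li+].[OH-]; iodomethane, CI
Why: Saponification opens the lactone (and the C13 ester) to a dicarboxylate that cannot relactonise, and O-alkylation of the carboxylates then gives the hydroxy diester without passing through the free hydroxy acid. Only acyl–oxygen bonds are broken, so C6 keeps its configuration.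

Step 9
Reactants: 16 hydroxy diester
Product: 17 bis-silyl diester (6α-OTBS; 8α-OTES)
Conditions: TBSOTf, 2,6-lutidine, CH2Cl2, 0 °C
Reagents that add atoms: tert-butyldimethylsilyl trifluoromethanesulfonate, CC(C)(C)[Si](C)(C)OS(=O)(=O)C(F)(F)F
Why: Silyl triflate protection of the hindered equatorial C6 alcohol; without it a C6 alkoxide would close back onto the C4 ester in the basic steps that follow.

Step 10
Reactants: 17 bis-silyl diester
Product: 19 methyl ketone (C13 ketone), via Weinreb amide 18 (not isolated)
Conditions: MeNH(OMe)·HCl, i-PrMgCl, THF, −20 °C; then MeMgBr, −20 → 0 °C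
Reagents that add atoms: methylmagnesium bromide, C[Mg]Br
Why: One-pot Weinreb ketone synthesis: the magnesium amide of N,O-dimethylhydroxylamine converts only the unhindered C13 ester to 18, and the chelated adduct of 18 with MeMgBr stops at the ketone. The C4 ester sits on a quaternary carbon next to the C6 silyl ether and should not react.

Step 11
Reactants: 19 methyl ketone
Product: 20 alkenyl triflate (C13(OTf)=CH2)
Conditions: KN(SiMe3)2, THF, −78 °C; then N-(5-chloropyridin-2-yl)bis(trifluoromethanesulfonyl)imide, −78 °C
Reagents that add atoms: N-(5-chloropyridin-2-yl)bis(trifluoromethanesulfonyl)imide, O=S(=O)(N(c1ccc(Cl)cn1)S(=O)(=O)C(F)(F)F)C(F)(F)F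
Why: Kinetic deprotonation at the methyl group (the less substituted α-position) and O-triflation of the enolate give the 1,1-disubstituted alkenyl triflate; the C4 ester has no α-hydrogen.

Step 12
Reactants: 21 but-3-yn-1-ol
Product: 22 tert-butyl(but-3-yn-1-yloxy)dimethylsilane
Conditions: TBSCl, imidazole, CH2Cl2, rt
Reagents that add atoms: tert-butyldimethylsilyl chloride, CC(C)(C)[Si](C)(C)Cl
Why: Standard silylation of a primary alcohol; the ether differentiates the two ends of the six-carbon piece and tolerates the organoaluminium step.

Step 13
Reactants: 22 tert-butyl(but-3-yn-1-yloxy)dimethylsilane; 23 ethylene oxide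
Product: 26 (E)-6-(tert-butyldimethylsilyloxy)-4-methylhex-3-en-1-ol, via alkenylalane 24 (not isolated), via lithium alanate 25 (not isolated)
Conditions: AlMe3, Cp2ZrCl2 (cat.), CH2Cl2, 0 °C → rt; then n-BuLi, THF, −78 °C; then 23, −78 → 0 °C
Reagents that add atoms: trimethylaluminium, C[Al](C)C
Why: Negishi zirconium-catalysed carboalumination adds methyl and aluminium syn across the alkyne with methyl on the internal carbon, which fixes the E geometry. The alanate formed with n-BuLi opens ethylene oxide with retention at the alkenyl carbon.

Step 14
Reactants: 26 (E)-6-(tert-butyldimethylsilyloxy)-4-methylhex-3-en-1-ol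
Product: 27 (2S,3S)-epoxy alcohol
Conditions: L-fructose-derived Shi ketone (30 mol %), KHSO5 (as its triple salt), K2CO3, Bu4NHSO4, MeCN/CH2(OMe)2/aq. Na2B4O7 buffer, 0 °C
Reagents that add atoms: potassium peroxymonosulfate, [K+].[O-]S(=O)(=O)OO
Why: Shi epoxidation by a chiral dioxirane through a spiro transition state is the method of choice for unfunctionalised E-trisubstituted alkenes. The D-fructose ketone gives (R,R)-epoxides with this substitution pattern, so its enantiomer should give the (S,S)-epoxide, which sets C16 and, after later inversion, C17.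

Step 15
Reactants: 27 (2S,3S)-epoxy alcohol
Product: 28 (2S,3S)-epoxy aldehyde
Conditions: Dess–Martin periodinane, NaHCO3, CH2Cl2, 0 °C; used without chromatography
Reagents that add atoms: none
Why: Dess–Martin oxidation is neutral when buffered, which matters because a β,γ-epoxy aldehyde eliminates to the γ-hydroxy enal with base; the aldehyde is used at once.

Step 16
Reactants: 20 alkenyl triflate; 28 (2S,3S)-epoxy aldehyde
Product: 30 allylic alcohol (both C14 epimers), via alkenylchromium species 29 (not isolated)
Conditions: CrCl2 (excess), NiCl2 (cat.), DMF, rt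
Reagents that add atoms: none
Why: Nozaki–Hiyama–Kishi coupling: zerovalent nickel formed from NiCl2 inserts into the C–OTf bond, the alkenyl group passes to chromium, and 29 adds to the aldehyde only, leaving esters, epoxide and silyl ethers. The remote C16 centre is not expected to control C14, so both epimers are carried into step 17.

Step 17
Reactants: 30 allylic alcohol (both C14 epimers)
Product: 31 enone (C14 ketone)
Conditions: Dess–Martin periodinane, NaHCO3, CH2Cl2, 0 °C
Reagents that add atoms: none
Why: Buffered Dess–Martin oxidation converges both epimers on one α-methylene ketone; the β,γ-epoxy ketone is base-sensitive and is taken on directly.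

Step 18
Reactants: 31 enone
Product: 32 (14S)-allylic alcohol
Conditions: (R)-2-methyl-CBS-oxazaborolidine (cat.), catecholborane, toluene, −78 °C
Reagents that add atoms: none
Why: Corey–Bakshi–Shibata reduction: the 2-substituted vinyl group acts as the large substituent and the C15 methylene as the small one, so the (R)-catalyst should deliver hydride to give the (14S)-alcohol. Catecholborane at low temperature avoids hydroboration of the alkene and reduction of the epoxide.

Step 19
Reactants: 32 (14S)-allylic alcohol
Product: 33 (14S)-mesylate
Conditions: MsCl, Et3N, CH2Cl2, −20 °C; used crude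
Reagents that add atoms: methanesulfonyl chloride, CS(=O)(=O)Cl
Why: Sulfonylation proceeds with retention at C14 and turns the carbinol into the leaving group for step 21. It also masks an alcohol that would otherwise open the epoxide to a tetrahydrofuran under the acid of step 20.

Step 20
Reactants: 33 (14S)-mesylate
Product: 34 hydroxy hydroperoxide ((16S)-OH; (17R)-OOH; (14S)-OMs)
Conditions: H2O2 (anhydrous, in Et2O), H3PMo12O40 (cat.), Et2O, 0 °C → rt
Reagents that add atoms: hydrogen peroxide, OO
Why: Acid-catalysed perhydrolysis of a trisubstituted epoxide: the heteropolyacid activates the oxirane oxygen and H2O2 attacks the tertiary C17 with inversion, leaving the C16 oxygen in place. Loss of a silyl ether here would not matter, since all three are removed in step 22.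

Step 21
Reactants: 34 hydroxy hydroperoxide
Product: 35 1,2-dioxane ((14R,16S,17R); C16–OH; C19–OTBS)
Conditions: Cs2CO3, DMF, 0 °C
Reagents that add atoms: none
Why: 6-exo-tet SN2 displacement of the allylic mesylate by the hydroperoxide anion, which is more acidic and more nucleophilic than the C16 alcohol; inversion gives (14R) and hence the axial C13 substituent. Mild carbonate base at low temperature limits Kornblum–DeLaMare cleavage of the product.

Step 22
Reactants: 35 1,2-dioxane
Product: 36 tetraol (free C6, C8, C16 and C19 hydroxyls)
Conditions: HF·pyridine, pyridine, THF, 0 °C → rt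
Reagents that add atoms: none
Why: Fluoride-mediated cleavage of both TBS ethers and the tertiary TES ether under buffered, base-free conditions that spare the peroxide, the ester and the alkene and do not drive the C6 alcohol onto the C4 ester.

Step 23
Reactants: 36 tetraol
Product: 39 target, via hydroxy aldehyde 37 (not isolated), via lactol 38 (not isolated)
Conditions: TEMPO (cat.), PhI(OAc)2, CH2Cl2, rt
Reagents that add atoms: none
Why: Oxoammonium-mediated oxidative lactonisation of a 1,4-diol: the primary C19 alcohol is oxidised to 37, which closes with the C16 hydroxyl to 38, and 38 is oxidised again to the trans-fused γ-lactone. The hindered secondary C6 alcohol and the tertiary C8 alcohol should not react, and the oxidant does not touch the O–O bond.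

## Compound list

1 | neoabietic acid (rings A/B trans, 5α-H, 9α-H, 10β-CH3; C4 with α-CO2H and β-CH3; ring C with C8=CH and exocyclic isopropylidene) | CC(C)=C1CC[C@@H]2[C@@]3(C)CCC[C@@](C)(C(=O)O)[C@@H]3CCC2=C1 | starting material
2 | enone acid (1 with the isopropylidene group replaced by a ketone oxygen) | O=C1CC[C@@H]2[C@@]3(C)CCC[C@@](C)(C(=O)O)[C@@H]3CCC2=C1 | intermediate (not isolated)
3 | keto diacid (trans-decalin; C8 ketone; C9β-CH2CH2CO2H; C4α-CO2H, C4β-CH3; C10β-CH3) | OC(=O)CC[C@@H]1[C@@]2(C)CCC[C@@](C)(C(=O)O)[C@@H]2CCC1=O | intermediate
4 | keto ester acid (3 with C13 as methyl ester) | COC(=O)CC[C@@H]1[C@@]2(C)CCC[C@@](C)(C(=O)O)[C@@H]2CCC1=O | intermediate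
5 | methylene ester acid (C8=CH2) | COC(=O)CC[C@@H]1[C@@]2(C)CCC[C@@](C)(C(=O)O)[C@@H]2CCC1=C | intermediate
6 | hydroxy ester acid (8α-OH, 8β-CH3) | COC(=O)CC[C@@H]1[C@@]2(C)CCC[C@@](C)(C(=O)O)[C@@H]2CC[C@@]1(C)O | intermediate
7 | bis-silyl compound (8α-OTES and C4 triethylsilyl ester) | COC(=O)CC[C@@H]1[C@@]2(C)CCC[C@@](C)(C(=O)O[Si](CC)(CC)CC)[C@@H]2CC[C@@]1(C)O[Si](CC)(CC)CC | intermediate (not isolated)
8 | silyl ether acid (8α-OTES, free C4α-CO2H) | COC(=O)CC[C@@H]1[C@@]2(C)CCC[C@@](C)(C(=O)O)[C@@H]2CC[C@@]1(C)O[Si](CC)(CC)CC | intermediate
9 | acid chloride (C4α-COCl) | COC(=O)CC[C@@H]1[C@@]2(C)CCC[C@@](C)(C(=O)Cl)[C@@H]2CC[C@@]1(C)O[Si](CC)(CC)CC | intermediate (not isolated)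
10 | carboxamide (C4α-CONH2, 8α-OTES, C13 methyl ester) | COC(=O)CC[C@@H]1[C@@]2(C)CCC[C@@](C)(C(N)=O)[C@@H]2CC[C@@]1(C)O[Si](CC)(CC)CC | intermediate (key-step precursor)
11 | N-iodoamide (C4α-CONHI) | COC(=O)CC[C@@H]1[C@@]2(C)CCC[C@@](C)(C(=O)NI)[C@@H]2CC[C@@]1(C)O[Si](CC)(CC)CC | intermediate (not isolated)
12 | 6-iodo amide (C6 configuration not defined) | COC(=O)CC[C@@H]1[C@@]2(C)CCC[C@@](C)(C(N)=O)[C@@H]2C(I)C[C@@]1(C)O[Si](CC)(CC)CC | intermediate (not isolated)
13 | iminolactone (C(=NH)–O bridge from the C4 carbon to C6α) | COC(=O)CC[C@@H]1[C@@]2(C)CCC[C@@](C)(C(=N)O3)[C@@H]2[C@@H]3C[C@@]1(C)O[Si](CC)(CC)CC | intermediate (not isolated)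
14 | γ-lactone (C4α-carbonyl–O–C6α bridge, 8α-OTES, C13 methyl ester) | COC(=O)CC[C@@H]1[C@@]2(C)CCC[C@@](C)(C(=O)O3)[C@@H]2[C@@H]3C[C@@]1(C)O[Si](CC)(CC)CC | intermediate (key-step product)
15 | dilithium dicarboxylate (6α-OH, C4 and C13 carboxylates, 8α-OTES) | [Li+].[Li+].[O-]C(=O)CC[C@@H]1[C@@]2(C)CCC[C@@](C)(C([O-])=O)[C@@H]2[C@@H](O)C[C@@]1(C)O[Si](CC)(CC)CC | intermediate (not isolated)
16 | hydroxy diester (6α-OH, C4α-CO2Me, C13 CO2Me, 8α-OTES) | COC(=O)CC[C@@H]1[C@@]2(C)CCC[C@@](C)(C(=O)OC)[C@@H]2[C@@H](O)C[C@@]1(C)O[Si](CC)(CC)CC | intermediate
17 | bis-silyl diester (6α-OTBS, 8α-OTES) | COC(=O)CC[C@@H]1[C@@]2(C)CCC[C@@](C)(C(=O)OC)[C@@H]2[C@@H](O[Si](C)(C)C(C)(C)C)C[C@@]1(C)O[Si](CC)(CC)CC | intermediate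
18 | Weinreb amide (C13 N-methoxy-N-methylamide) | CON(C)C(=O)CC[C@@H]1[C@@]2(C)CCC[C@@](C)(C(=O)OC)[C@@H]2[C@@H](O[Si](C)(C)C(C)(C)C)C[C@@]1(C)O[Si](CC)(CC)CC | intermediate (not isolated)
19 | methyl ketone (C13 ketone) | CC(=O)CC[C@@H]1[C@@]2(C)CCC[C@@](C)(C(=O)OC)[C@@H]2[C@@H](O[Si](C)(C)C(C)(C)C)C[C@@]1(C)O[Si](CC)(CC)CC | intermediate
20 | alkenyl triflate (C13(OTf)=CH2) | C=C(OS(=O)(=O)C(F)(F)F)CC[C@@H]1[C@@]2(C)CCC[C@@](C)(C(=O)OC)[C@@H]2[C@@H](O[Si](C)(C)C(C)(C)C)C[C@@]1(C)O[Si](CC)(CC)CC | intermediate
21 | but-3-yn-1-ol | C#CCCO | starting material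
22 | tert-butyl(but-3-yn-1-yloxy)dimethylsilane | C#CCCO[Si](C)(C)C(C)(C)C | intermediate
23 | ethylene oxide | C1CO1 | starting material
24 | (E)-alkenyl(dimethyl)alane (Al and methyl cis) | C[Al](C)/C=C(\C)CCO[Si](C)(C)C(C)(C)C | intermediate (not isolated)
25 | lithium (E)-alkenyl(butyl)dimethylaluminate | [Li+].CCCC[Al-](C)(C)/C=C(\C)CCO[Si](C)(C)C(C)(C)C | intermediate (not isolated)
26 | (E)-6-(tert-butyldimethylsilyloxy)-4-methylhex-3-en-1-ol | OCC/C=C(\C)CCO[Si](C)(C)C(C)(C)C | intermediate
27 | 2-[(2S,3S)-3-[2-(tert-butyldimethylsilyloxy)ethyl]-3-methyloxiran-2-yl]ethan-1-ol | OCC[C@@H]1O[C@@]1(C)CCO[Si](C)(C)C(C)(C)C | intermediate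
28 | 2-[(2S,3S)-3-[2-(tert-butyldimethylsilyloxy)ethyl]-3-methyloxiran-2-yl]acetaldehyde | O=CC[C@@H]1O[C@@]1(C)CCO[Si](C)(C)C(C)(C)C | intermediate
29 | alkenylchromium dichloride derived from 20 | C=C([Cr](Cl)Cl)CC[C@@H]1[C@@]2(C)CCC[C@@](C)(C(=O)OC)[C@@H]2[C@@H](O[Si](C)(C)C(C)(C)C)C[C@@]1(C)O[Si](CC)(CC)CC | intermediate (not isolated)
30 | allylic alcohol (C14–OH, both epimers; (16S,17S)-epoxide; C19–OTBS) | C=C(CC[C@@H]1[C@@]2(C)CCC[C@@](C)(C(=O)OC)[C@@H]2[C@@H](O[Si](C)(C)C(C)(C)C)C[C@@]1(C)O[Si](CC)(CC)CC)C(O)C[C@@H]3O[C@@]3(C)CCO[Si](C)(C)C(C)(C)C | intermediate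
31 | enone (C14 ketone, C13=CH2) | C=C(CC[C@@H]1[C@@]2(C)CCC[C@@](C)(C(=O)OC)[C@@H]2[C@@H](O[Si](C)(C)C(C)(C)C)C[C@@]1(C)O[Si](CC)(CC)CC)C(=O)C[C@@H]3O[C@@]3(C)CCO[Si](C)(C)C(C)(C)C | intermediate
32 | (14S)-allylic alcohol | C=C(CC[C@@H]1[C@@]2(C)CCC[C@@](C)(C(=O)OC)[C@@H]2[C@@H](O[Si](C)(C)C(C)(C)C)C[C@@]1(C)O[Si](CC)(CC)CC)[C@@H](O)C[C@@H]3O[C@@]3(C)CCO[Si](C)(C)C(C)(C)C | intermediate
33 | (14S)-mesylate | C=C(CC[C@@H]1[C@@]2(C)CCC[C@@](C)(C(=O)OC)[C@@H]2[C@@H](O[Si](C)(C)C(C)(C)C)C[C@@]1(C)O[Si](CC)(CC)CC)[C@@H](OS(C)(=O)=O)C[C@@H]3O[C@@]3(C)CCO[Si](C)(C)C(C)(C)C | intermediate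
34 | hydroxy hydroperoxide ((14S)-OMs, (16S)-OH, (17R)-OOH) | C=C(CC[C@@H]1[C@@]2(C)CCC[C@@](C)(C(=O)OC)[C@@H]2[C@@H](O[Si](C)(C)C(C)(C)C)C[C@@]1(C)O[Si](CC)(CC)CC)[C@@H](OS(C)(=O)=O)C[C@H](O)[C@@](C)(CCO[Si](C)(C)C(C)(C)C)OO | intermediate
35 | 1,2-dioxane ((14R,16S,17R); C16–OH; C17 with CH3 and CH2CH2OTBS; 6α-OTBS, 8α-OTES) | C=C(CC[C@@H]1[C@@]2(C)CCC[C@@](C)(C(=O)OC)[C@@H]2[C@@H](O[Si](C)(C)C(C)(C)C)C[C@@]1(C)O[Si](CC)(CC)CC)[C@H]3C[C@H](O)[C@@](C)(CCO[Si](C)(C)C(C)(C)C)OO3 | intermediate
36 | tetraol (35 without its three silyl groups) | C=C(CC[C@@H]1[C@@]2(C)CCC[C@@](C)(C(=O)OC)[C@@H]2[C@@H](O)C[C@@]1(C)O)[C@H]3C[C@H](O)[C@@](C)(CCO)OO3 | intermediate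
37 | hydroxy aldehyde (C19 aldehyde, C16–OH) | C=C(CC[C@@H]1[C@@]2(C)CCC[C@@](C)(C(=O)OC)[C@@H]2[C@@H](O)C[C@@]1(C)O)[C@H]3C[C@H](O)[C@@](C)(CC=O)OO3 | intermediate (not isolated)
38 | lactol (C19 hemiacetal, either epimer) | C=C(CC[C@@H]1[C@@]2(C)CCC[C@@](C)(C(=O)OC)[C@@H]2[C@@H](O)C[C@@]1(C)O)[C@H]3C[C@@H]4OC(O)C[C@@]4(C)OO3 | intermediate (not isolated)
39 | CNP0162504.1 (trans-fused dioxane γ-lactone, 14R,16S,17R; 6α-OH, 8α-OH, C4α-CO2Me) | C=C(CC[C@@H]1[C@@]2(C)CCC[C@@](C)(C(=O)OC)[C@@H]2[C@@H](O)C[C@@]1(C)O)[C@H]1C[C@@H]2OC(=O)C[C@@]2(C)OO1 | target

## Step count and least certain steps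

Total: 23 steps. Longest linear sequence: 19 steps (steps 1–11 and 16–23, from 1). The six-carbon piece takes 4 steps (12–15, from 21).

Step 7 (key step). The most likely failure is diversion of the N-iodoamide before hydrogen transfer: Hofmann-type migration of the tertiary C4 to nitrogen is easy under a trivalent-iodine oxidant, closure may go through nitrogen to a lactam, and the acid released may remove the tertiary silyl ether and expose C8–OH to hypoiodite fragmentation. The fallback keeps the geometric idea but changes the radical. It sets out from 8: BH3·SMe2 should reduce the free C4 acid in the presence of the C13 ester to the neopentyl alcohol F1. Its hypoiodite (PhI(OAc)2, I2, hν, cyclohexane) gives an alkoxyl radical that makes the same 1,5-hydrogen transfer from C6 and closes to the bridged tetrahydrofuran F2. RuCl3/NaIO4 then oxidises the ether CH2 to the carbonyl and returns to the route at 14.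

Step 4. The risk is poor facial selectivity when O2 captures the planar C8 radical, and cyclisation of the new tertiary alkoxide onto the C13 ester to a δ-lactone. The fallback installs the oxygen by a polar, face-selective reagent. It sets out from 5: mCPBA should epoxidise the exocyclic alkene from the α face (away from the C10 methyl) to the spiro-epoxide F3. MgI2 opens F3 at the primary carbon to the iodohydrin F4, and Bu3SnH/AIBN removes the iodine and returns to 6.

Step 16. The risk is loss of the aldehyde before it couples: β-elimination of the epoxy aldehyde to a γ-hydroxy enal, or opening of the epoxide by Lewis-acidic trivalent chromium. The fallback postpones the epoxide. It sets out from 26 (and 20): Dess–Martin oxidation gives the alkenal F5, and the same NiCl2/CrCl2 coupling with 20 gives the dienol F6. Oxidation gives the dienone F7 and the same oxazaborolidine reduction gives the (14S)-dienol F8. Shi epoxidation of the trisubstituted alkene of F8 (faster than the 1,1-disubstituted one) returns to 32.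

Step 20. The risks are ionisation or allylic transposition of the mesylate in the acidic medium, partial cationic character at C17 that erodes the inversion, and attack at C16. The fallback uses a sturdier electrophile and a double inversion. It sets out from 31: the (S)-oxazaborolidine gives the (14R)-alcohol F9, and hexachloroacetone/PPh3 converts it with inversion to the (14S)-chloride F10. Perhydrolysis as in step 20 gives F11, and Cs2CO3 in DMF closes the ring with a second inversion, returning to 35.

Step 23. The risk is over-oxidation of the unprotected secondary C6 alcohol while the lactol is being oxidised. The fallback keeps C6 protected during the oxidation at the cost of one step. It sets out from 35: camphorsulfonic acid in MeOH at 0 °C should remove the primary TBS ether and the tertiary TES ether but not the hindered C6 TBS ether, giving F12. TEMPO/PhI(OAc)2 then gives the lactone F13, and HF·pyridine returns to 39.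

## Further compounds

F1 | step 7 | C4α-hydroxymethyl compound (8α-OTES, C13 methyl ester) | COC(=O)CC[C@@H]1[C@@]2(C)CCC[C@@](C)(CO)[C@@H]2CC[C@@]1(C)O[Si](CC)(CC)CC
F2 | step 7 | bridged tetrahydrofuran (C4α-CH2–O–C6α) | COC(=O)CC[C@@H]1[C@@]2(C)CCC[C@@](C)(CO3)[C@@H]2[C@@H]3C[C@@]1(C)O[Si](CC)(CC)CC
F3 | step 4 | C8 spiro-epoxide (oxygen α) | COC(=O)CC[C@@H]1[C@@]2(C)CCC[C@@](C)(C(=O)O)[C@@H]2CC[C@]13CO3
F4 | step 4 | iodohydrin (8α-OH, 8β-CH2I) | COC(=O)CC[C@@H]1[C@@]2(C)CCC[C@@](C)(C(=O)O)[C@@H]2CC[C@@]1(CI)O
F5 | step 16 | (E)-6-(tert-butyldimethylsilyloxy)-4-methylhex-3-enal | O=CC/C=C(\C)CCO[Si](C)(C)C(C)(C)C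
F6 | step 16 | dienol (C14–OH, both epimers; C16=C17 E) | C=C(CC[C@@H]1[C@@]2(C)CCC[C@@](C)(C(=O)OC)[C@@H]2[C@@H](O[Si](C)(C)C(C)(C)C)C[C@@]1(C)O[Si](CC)(CC)CC)C(O)C/C=C(\C)CCO[Si](C)(C)C(C)(C)C
F7 | step 16 | dienone (C14 ketone; C16=C17 E) | C=C(CC[C@@H]1[C@@]2(C)CCC[C@@](C)(C(=O)OC)[C@@H]2[C@@H](O[Si](C)(C)C(C)(C)C)C[C@@]1(C)O[Si](CC)(CC)CC)C(=O)C/C=C(\C)CCO[Si](C)(C)C(C)(C)C
F8 | step 16 | (14S)-dienol | C=C(CC[C@@H]1[C@@]2(C)CCC[C@@](C)(C(=O)OC)[C@@H]2[C@@H](O[Si](C)(C)C(C)(C)C)C[C@@]1(C)O[Si](CC)(CC)CC)[C@@H](O)C/C=C(\C)CCO[Si](C)(C)C(C)(C)C
F9 | step 20 | (14R)-allylic alcohol | C=C(CC[C@@H]1[C@@]2(C)CCC[C@@](C)(C(=O)OC)[C@@H]2[C@@H](O[Si](C)(C)C(C)(C)C)C[C@@]1(C)O[Si](CC)(CC)CC)[C@H](O)C[C@@H]3O[C@@]3(C)CCO[Si](C)(C)C(C)(C)C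
F10 | step 20 | (14S)-allylic chloride | C=C(CC[C@@H]1[C@@]2(C)CCC[C@@](C)(C(=O)OC)[C@@H]2[C@@H](O[Si](C)(C)C(C)(C)C)C[C@@]1(C)O[Si](CC)(CC)CC)[C@@H](Cl)C[C@@H]3O[C@@]3(C)CCO[Si](C)(C)C(C)(C)C
F11 | step 20 | chloro hydroxy hydroperoxide ((14S)-Cl, (16S)-OH, (17R)-OOH) | C=C(CC[C@@H]1[C@@]2(C)CCC[C@@](C)(C(=O)OC)[C@@H]2[C@@H](O[Si](C)(C)C(C)(C)C)C[C@@]1(C)O[Si](CC)(CC)CC)[C@@H](Cl)C[C@H](O)[C@@](C)(CCO[Si](C)(C)C(C)(C)C)OO
F12 | step 23 | dioxane triol with 6α-OTBS (free C8, C16, C19 hydroxyls) | C=C(CC[C@@H]1[C@@]2(C)CCC[C@@](C)(C(=O)OC)[C@@H]2[C@@H](O[Si](C)(C)C(C)(C)C)C[C@@]1(C)O)[C@H]3C[C@H](O)[C@@](C)(CCO)OO3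
F13 | step 23 | 6α-OTBS ether of the target | C=C(CC[C@@H]1[C@@]2(C)CCC[C@@](C)(C(=O)OC)[C@@H]2[C@@H](O[Si](C)(C)C(C)(C)C)C[C@@]1(C)O)[C@H]3C[C@@H]4OC(=O)C[C@@]4(C)OO3
A1 | alternative 1 | open-chain epoxy dienoic acid (C3–C4 epoxide, E-alkenes C5=C10 and C8=C9, 6-benzyloxy, C4 benzyloxymethyl) | OC(=O)C/C=C(\C)C[C@H](OCc1ccccc1)/C=C(\C)CC[C@@H]2O[C@@]2(C)COCc1ccccc1
A2 | alternative 1 | tricyclic lactone (3β-hydroxy, 4α-benzyloxymethyl, 6α-benzyloxy, 8α,12-lactone) | O=C1C[C@@H]2[C@@]3(C)CC[C@H](O)[C@@](C)(COCc4ccccc4)[C@@H]3[C@@H](OCc3ccccc3)C[C@@]2(C)O1
A3 | alternative 2 | triene ester (acetonide of the C8/C11 diol; E-diene on C9; E-2-methylenoate at C4=C5; 6-OTBS) | CC1(C)OC[C@H](/C(C)=C/C=C)[C@@](C)(C[C@H](O[Si](C)(C)C(C)(C)C)/C=C(\C)C(=O)OC)O1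
A4 | alternative 2 | trans-fused octalin with C1=C2 alkene | CC1(C)OC[C@@H]2[C@@]3(C)C=CC[C@@](C)(C(=O)OC)[C@@H]3[C@@H](O[Si](C)(C)C(C)(C)C)C[C@@]2(C)O1
A5 | alternative 3 | hydroxy hydroperoxy mesylate (C19 4-methoxybenzyl ether, 6α-OTBS, free 8α-OH) | C=C(CC[C@@H]1[C@@]2(C)CCC[C@@](C)(C(=O)OC)[C@@H]2[C@@H](O[Si](C)(C)C(C)(C)C)C[C@@]1(C)O)[C@@H](OS(C)(=O)=O)C[C@H](O)[C@@](C)(CCOCc2ccc(OC)cc2)OO
A6 | alternative 3 | 1,2-dioxane with C16 alcohol and 4-methoxybenzyl-protected hydroxyethyl arm | C=C(CC[C@@H]1[C@@]2(C)CCC[C@@](C)(C(=O)OC)[C@@H]2[C@@H](O[Si](C)(C)C(C)(C)C)C[C@@]1(C)O)[C@H]1C[C@H](O)[C@@](C)(CCOCc2ccc(OC)cc2)OO1
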